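A one-step world, with Z + X giving E and nothing further, rewards every added X, but in these flasks X also takes E away to X.E.

    Z + X → L + J (k1 = 0.0046 /M/s)
    L → E (k2 = 2.9 × 10⁻⁴ /s)
    X + E → X.E (k3 = 6.1 × 10⁻⁴ /M/s)
    Z + Q → Z.Q (k4 = 0.93 /M/s)

| flask | Z | X | Q | time | remark |
|---|---|---|---|---|---|
| east | 0.050 M | 0.500 equiv (in portions, 3) | 1.00 mM | 10 h | the portions of X follow each other after 4.0 min, the first at the start |
| south-west | 0.050 M | 1.00 equiv (in portions, 3) | 1.00 mM | 10 h | the portions of X follow each other after 4.0 min, the first at the start |
| south | 0.050 M | 2.00 equiv (in portions, 3) | 1.00 mM | 10 h | the portions of X follow each other after 4.0 min, the first at the start |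
| north-east | 0.050 M | 4.00 equiv (in portions, 3) | 1.00 mM | 10 h | the portions of X follow each other after 4.0 min, the first at the start |
| north-west | 0.050 M | 8.00 equiv (in portions, 3) | 1.00 mM | 10 h | the portions of X follow each other after 4.0 min, the first at the start |

- amount of E at the end, in percent of the Z charged for east, south-west, south, north-east, north-west, in this order
- the course of these numbers from the first flask to the last (rises, then falls / rises all the way / falls, then rises / falls all the way / hardly changes)

- "hardly changes" means that all values lie within two and a half points (for a concentration: within two and a half percent of the largest)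
- run time (east): 10 h

We divide the rate at which X destroys E by the rate at which X consumes Z. Both [X] and time cancel, which leaves σ[E]/[Z], where the selectivity factor σ, the constant of E's loss over that of Z's use, is 0.133.

Q takes 2.00 % of the Z first, because in east the half-life of Z by step 4 alone, with Q held at its charge, is 0.21 h, against 1.7 h by step 1 alone with the whole charge of X present at once. L has a half-life of 0.66 h, short beside the 10 h run, so we count it as E at once.

Let z be the part left of the Z that Q spares, and y the E formed per unit of that Z. The ratio then integrates to y = (z^σ − z)/(1 − σ). This curve peaks where z = σy, at y = σ^(σ/(1 − σ)).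

Our reckoning therefore gives a peak of 72.0 % of the Z charged, reached once 1.05 of X has been used. That point lies between the 0.500 equiv of east and the 8.00 equiv of north-west, so our reckoning says that the row rises, then falls. It goes no further, since placing each flask on the curve needs its final [Z].

The forecast gives 45.5 %, 72 %, 50 %, 10 % and 0.4 %, a row that rises, then falls, with the loss of E at large excess “with the loss growing roughly exponentially with the leftover X”.

The flasks end at 46.4 %, 73.4 %, 50.3 %, 10.5 % and 0.362 %, a row that rises, then falls. The row turns at 1.1 equiv, between the 1.00 equiv of south-west and the 2.00 equiv of south. East ends with 49.9 % of its Z, where the curve with σ gives 45.8 % of E against the 46.4 % found. South-west ends with 13.7 % of its Z, where the same curve gives 71.3 % against the 73.4 % found.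

(The numbers are those of an exercise; the flask was simulated.)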